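**Plan**
- Target 12 is the achiral methylene-bridged dimer of 3-methylphloracetophenone; in each ring the atoms are numbered C1 (acetyl), C2 (OH), C3 (CH3), C4 (OH), C5 (bridge CH2), C6 (OH).
- Retrosynthesis cuts first the four O–ethyl bonds at C2 and C6 and the two C1–acetyl bonds, then in each ring C3–C4, C1–C2 and C4–C5, and last the four-membered rings of the resulting bis(3-ethoxycyclobutenone).
- Enabling feature: the 1,3,5-oxygen pattern lets C4–C5–C6–C1 of each ring be read as a vinylketene (C4 ketene carbonyl carbon, C5 bridge-bearing terminus, C6 ethoxy carbon, C1 CH) and C3–C2 as the methyl-bearing and oxygen-bearing carbons of an ynol ether.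
- Forward: both cyclobutenones arise together from the glutaryl chain (step 1), both benzene rings arise together in step 2, then C1 is acetylated and the ethers are cleaved.
- Stereochemistry: the target has no stereocentre; those of the cyclobutenone and of later intermediates form without control and vanish on aromatization.

Key step: step 2

Remark: the diastereomer mixtures of 4, 7 and 9 are carried on as such; 3 and 6–9 are written in their symmetrical form, although the two ends of each molecule react independently of one another.

**Route**

Step 1
Reactants: 1 glutaryl dichloride; 2 ethoxyacetylene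
Product: 4 4,4'-methylenebis(3-ethoxycyclobut-2-en-1-one) (meso/racemic mixture), via bis-ketene penta-1,4-diene-1,5-dione 3 (not isolated)
Conditions: Et3N (2.5 equiv), 2 (4 equiv), Et2O–hexanes, 0 °C to 35 °C, 1 added slowly by syringe pump
Reagents that add atoms: none
Why: Et3N dehydrochlorinates each acyl chloride terminus to an aldoketene, which the ynol ether traps in a regioselective ketene–alkyne (2+2) cycloaddition (ketene carbonyl carbon to the unsubstituted alkyne carbon), placing ethoxy at C3 and the chain at C4 of each ring; the two stereocentres form without control, and slow addition into excess 2 keeps free ketene low.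

Step 2
Reactants: 4 4,4'-methylenebis(3-ethoxycyclobut-2-en-1-one); 5 1-ethoxyprop-1-yne
Product: 10 bis(4,6-diethoxy-2-hydroxy-3-methylphenyl)methane, via bis(vinylketene) 6 (not isolated), via bis(4-alkenylcyclobutenone) 7 (not isolated), via bis(dienylketene) 8 (not isolated), via bis(cyclohexa-2,4-dienone) 9 (not isolated)
Conditions: 5 (6 equiv), PhMe (0.05 M), sealed tube, 80 °C; then excess 5 evaporated, PhMe, 110 °C
Reagents that add atoms: none
Why: Each cyclobutenone of 4 should open at 80 °C in a conrotatory four-electron electrocyclic reaction (chain outward) to a vinylketene arm of 6, whose ketene C=C adds ynol ether 5 in a (2+2) cycloaddition to give the 4-alkenylcyclobutenone arms of 7; a second four-electron opening gives the dienylketene arms of 8, which cyclize and tautomerize via 9 to the phenol rings of 10. The closest known reaction is the Danheiser benzannulation of cyclobutenones with alkoxyalkynes, run here at both ends of one molecule. Each benzene ring closes by a thermal disrotatory six-electron electrocyclization that joins the ketene carbonyl carbon (C4) to the bridge-bearing carbon (C5), after the (2+2) step has made C4–C3 and C1–C2. No stereocentre survives: those of 4, 7 and 9 are erased when each ring aromatizes, and the reversible ring openings funnel alkene isomers through the cyclizable (3E)-dienylketene. The step needs regioselective ketene–alkyne union and capture of the ketene by 5 rather than by the phenol being formed; alkyne polarization secures the first (the electrophilic ketene carbonyl carbon bonds to the methyl-bearing carbon β to oxygen, giving the 1,3,5-oxygen pattern with methyl and bridge flanking the new hydroxyl), and a large excess of 5 at moderate dilution should secure the second. The first stage is held at 80 °C because ethyl ynol ethers lose ethylene by a retro-ene reaction above roughly 100–120 °C, so excess 5 is removed before the final heating.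

Step 3
Reactants: 10 bis(4,6-diethoxy-2-hydroxy-3-methylphenyl)methane
Product: 11 bis(3-acetyl-2,4-diethoxy-6-hydroxy-5-methylphenyl)methane
Conditions: AcCl (2.4 equiv), SnCl4 (3 equiv), CH2Cl2, −20 °C to 0 °C; aq. HCl work-up
Reagents that add atoms: acetyl chloride, CC(Cl)=O
Why: Friedel–Crafts acylation at the only unsubstituted carbon of each ring, which is flanked by two ethoxy groups and para to the hydroxyl and so should be far more nucleophilic than the hindered phenol oxygen, while each acetyl group deactivates its ring against over-reaction and acid scission of the bridge.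

Step 4
Reactants: 11 bis(3-acetyl-2,4-diethoxy-6-hydroxy-5-methylphenyl)methane
Product: 12 bis(3-acetyl-2,4,6-trihydroxy-5-methylphenyl)methane
Conditions: BBr3 (10 equiv), CH2Cl2, −78 °C to rt; then ice–water
Reagents that add atoms: none
Why: Lewis acid cleavage of aryl alkyl ethers with BBr3, assisted because every ethoxy group is ortho to an acetyl carbonyl that chelates boron, and tolerated by the bridge because each ring now carries a deactivating acyl group.

**Compound list**
1 | glutaryl dichloride (pentanedioyl dichloride) | O=C(Cl)CCCC(=O)Cl | starting material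
2 | ethoxyacetylene (ethoxyethyne) | C#COCC | starting material
3 | penta-1,4-diene-1,5-dione (bis-ketene, not isolated) | O=C=CCC=C=O | intermediate
4 | 4,4'-methylenebis(3-ethoxycyclobut-2-en-1-one), mixture of meso and racemic diastereomers | CCOC1=CC(=O)C1CC1C(=O)C=C1OCC | intermediate
5 | 1-ethoxyprop-1-yne | CC#COCC | starting material
6 | (3Z,6Z)-3,7-diethoxynona-1,3,6,8-tetraene-1,9-dione (bis(vinylketene), not isolated) | O=C=C/C(OCC)=C/C/C=C(OCC)/C=C=O | intermediate
7 | 4,4'-[(1Z,4Z)-1,5-diethoxypenta-1,4-diene-1,5-diyl]bis(3-ethoxy-2-methylcyclobut-2-en-1-one), ring stereocentres as a mixture (not isolated) | CCOC1=C(C)C(=O)C1/C(OCC)=C/C/C=C(OCC)/C1C(=O)C(C)=C1OCC | intermediate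
8 | (3E,5Z,8Z,10E)-3,5,9,11-tetraethoxy-2,12-dimethyltrideca-1,3,5,8,10,12-hexaene-1,13-dione (bis(dienylketene), not isolated) | O=C=C(C)/C(OCC)=C\C(OCC)=C\C/C=C(OCC)/C=C(OCC)\C(C)=C=O | intermediate
9 | 6,6'-methylenebis(3,5-diethoxy-2-methylcyclohexa-2,4-dien-1-one), mixture of diastereomers (not isolated) | CCOC1=CC(OCC)=C(C)C(=O)C1CC1C(=O)C(C)=C(OCC)C=C1OCC | intermediate
10 | bis(4,6-diethoxy-2-hydroxy-3-methylphenyl)methane | CCOc1cc(OCC)c(Cc2c(OCC)cc(OCC)c(C)c2O)c(O)c1C | intermediate
11 | bis(3-acetyl-2,4-diethoxy-6-hydroxy-5-methylphenyl)methane | CCOc1c(C(C)=O)c(OCC)c(Cc2c(OCC)c(C(C)=O)c(OCC)c(C)c2O)c(O)c1C | intermediate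
12 | bis(3-acetyl-2,4,6-trihydroxy-5-methylphenyl)methane (CNP0190887.0, achiral) | CC(=O)c1c(O)c(C)c(O)c(Cc2c(O)c(C)c(O)c(C(C)=O)c2O)c1O | target

**Step count**
Total steps: 4. Longest linear sequence: 4 steps (1 → 4 → 10 → 11 → 12).

**Steps most likely to fail**

Step 2 (key step). What may go wrong: phenol rings formed early add through oxygen to vinylketene arms of other molecules and give aryl esters and oligomers, the donor-substituted vinylketene is captured too slowly by the ethyl ynol ether, and prolonged heating erodes the ynol ether by loss of ethylene. Fallback: setting out from 4, the partner is changed to the more ketenophilic and thermally robust siloxyalkyne triisopropyl(prop-1-yn-1-yloxy)silane F1, which is not commercial and would be made separately from ethyl acetate by ynolate homologation and O-silylation with iPr3SiCl. The same benzannulation (PhMe, 80 to 120 °C) should give bis[6-ethoxy-2-hydroxy-3-methyl-4-(triisopropylsilyloxy)phenyl]methane F2. TBAF in THF at 0 °C would remove the silyl groups to give bis(6-ethoxy-2,4-dihydroxy-3-methylphenyl)methane F3. Ortho-directed C-acetylation next to the freed hydroxyl (AcCl, TiCl4, CH2Cl2, 0 °C) would give bis(3-acetyl-2-ethoxy-4,6-dihydroxy-5-methylphenyl)methane F4, and BBr3 would cleave the two remaining ethyl ethers, rejoining the route at 12.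

Step 1. What may go wrong: after the first dehydrochlorination the ketene terminus or its enolate is captured by the acyl chloride at the other end of the same three-carbon chain (six-membered enol lactone), or the aldoketene termini dimerize and oligomerize faster than 2 traps them. Fallback: the two cyclobutenones are built one after the other, so that a ketene never faces an acyl chloride. It sets out from 2, which is combined with the commercial half-ester chloride methyl 5-chloro-5-oxopentanoate F5 and Et3N; the ketene methyl 5-oxopent-4-enoate F6 (not isolated) should be trapped as racemic methyl 3-(2-ethoxy-4-oxocyclobut-2-en-1-yl)propanoate F7. Hydrolysis at neutral pH with pig liver esterase (phosphate buffer, pH 7), chosen to spare the vinylogous ester, would give 3-(2-ethoxy-4-oxocyclobut-2-en-1-yl)propanoic acid F8. 1-Chloro-N,N,2-trimethylprop-1-en-1-amine in CH2Cl2 would convert it under neutral conditions into 3-(2-ethoxy-4-oxocyclobut-2-en-1-yl)propanoyl chloride F9. Et3N and a second portion of 2 would then lead through the ketene 3-ethoxy-4-(3-oxoprop-2-en-1-yl)cyclobut-2-en-1-one F10 (not isolated) back to 4.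

Step 3. What may go wrong: acetylation at the phenol oxygens competes with ring acylation, and Lewis acid bound at the free phenols slows the second C-acylation, so that mixtures of mono-acylated and O-acylated material result. Fallback: setting out from 10, the two phenols are capped first (EtI, K2CO3, DMF, 60 °C) to give bis(2,4,6-triethoxy-3-methylphenyl)methane F11, in which the ring carbon is the only nucleophilic site. Friedel–Crafts acetylation (AcCl, AlCl3, CH2Cl2, −20 °C), the standard reaction of 1,3,5-trialkoxybenzenes, would give bis(3-acetyl-2,4,6-triethoxy-5-methylphenyl)methane F12, and BBr3 would then cleave all six ethyl ethers, returning to the route at 12.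

**Further compounds**
F1 | step 2 | triisopropyl(prop-1-yn-1-yloxy)silane | CC#CO[Si](C(C)C)(C(C)C)C(C)C
F2 | step 2 | bis[6-ethoxy-2-hydroxy-3-methyl-4-(triisopropylsilyloxy)phenyl]methane | CCOc1cc(O[Si](C(C)C)(C(C)C)C(C)C)c(C)c(O)c1Cc1c(OCC)cc(O[Si](C(C)C)(C(C)C)C(C)C)c(C)c1O
F3 | step 2 | bis(6-ethoxy-2,4-dihydroxy-3-methylphenyl)methane | CCOc1cc(O)c(C)c(O)c1Cc1c(OCC)cc(O)c(C)c1O
F4 | step 2 | bis(3-acetyl-2-ethoxy-4,6-dihydroxy-5-methylphenyl)methane | CCOc1c(C(C)=O)c(O)c(C)c(O)c1Cc1c(OCC)c(C(C)=O)c(O)c(C)c1O
F5 | step 1 | methyl 5-chloro-5-oxopentanoate | COC(=O)CCCC(Cl)=O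
F6 | step 1 | methyl 5-oxopent-4-enoate | COC(=O)CCC=C=O
F7 | step 1 | methyl 3-(2-ethoxy-4-oxocyclobut-2-en-1-yl)propanoate (racemic) | CCOC1=CC(=O)C1CCC(=O)OC
F8 | step 1 | 3-(2-ethoxy-4-oxocyclobut-2-en-1-yl)propanoic acid (racemic) | CCOC1=CC(=O)C1CCC(=O)O
F9 | step 1 | 3-(2-ethoxy-4-oxocyclobut-2-en-1-yl)propanoyl chloride (racemic) | CCOC1=CC(=O)C1CCC(Cl)=O
F10 | step 1 | 3-ethoxy-4-(3-oxoprop-2-en-1-yl)cyclobut-2-en-1-one (racemic) | CCOC1=CC(=O)C1CC=C=O
F11 | step 3 | bis(2,4,6-triethoxy-3-methylphenyl)methane | CCOc1cc(OCC)c(Cc2c(OCC)cc(OCC)c(C)c2OCC)c(OCC)c1C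
F12 | step 3 | bis(3-acetyl-2,4,6-triethoxy-5-methylphenyl)methane | CCOc1c(C(C)=O)c(OCC)c(Cc2c(OCC)c(C(C)=O)c(OCC)c(C)c2OCC)c(OCC)c1C
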